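**Retrosynthetic overview**

- The strategy rests on ring A (C4a, C5, C6, C7, C8, C8a) with oxygen on C5, C7 and C8a (as O1), joined through C4a to the C4 carbonyl, C3 and the oxygen-bearing C2. These nine carbons are the folded form of a chain with oxygen on every second carbon, running from the ring B aroyl carbon (C2) to a carboxyl carbon (C8a).
- Key disconnection: C4a–C8a (Claisen) and O1–C2 (addition–elimination) are cut together, giving a 4-hydroxy-2-pyranone that masks two ketones and the ester, with the aroyl carbonyl held as its methyl enol ether.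
- The pyranone precursor comes from the dianion of 4-hydroxy-6-methyl-2-pyranone and a ring B β-methoxyacrylate, itself made from the ring B methyl ester by Claisen condensation and O-methylation.
- The ring B ester with its side chain comes from an auxiliary-controlled anti-aldol (C7''–C8'' bond) of an aryloxyacetyl imide with 4-(benzyloxy)benzaldehyde; the aryl ether oxygen is alkylated on methyl syringate beforehand.
- Ring order: rings B and D and the pyranone are purchased; ring A and then ring C form in one operation; acetonide and benzyl ether are removed last.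

Key step: step 10

Assumption: the side chain is numbered C7'' (carbinol), C8'' (aryloxy carbon), C9'' (CH2OH); the target is the erythro (7''S,8''R) isomer, which is the anti relationship in the zigzag drawing, so an anti-selective aldol is required. The enol ether of 15–19 is drawn E although either geometry would serve.

Notation: "ArB" = 4-{[(4S,5R)-4-[4-(benzyloxy)phenyl]-2,2-dimethyl-1,3-dioxan-5-yl]oxy}-3,5-dimethoxyphenyl (ring B with the acetonide-protected side chain).

**Route**

Step 1
Reactants: 1 methyl syringate; 2 tert-butyl bromoacetate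
Product: 3 tert-butyl 2-[2,6-dimethoxy-4-(methoxycarbonyl)phenoxy]acetate
Conditions: K2CO3, DMF, 60 °C
Reagents that add atoms: none
Why: Williamson ether synthesis in which the phenoxide displaces bromide from a primary α-bromo ester by SN2, a reaction that tolerates the two flanking methoxy groups, and the tert-butyl ester can later be removed without touching the ring B methyl ester.

Step 2
Reactants: 3 tert-butyl 2-[2,6-dimethoxy-4-(methoxycarbonyl)phenoxy]acetate
Product: 4 2-[2,6-dimethoxy-4-(methoxycarbonyl)phenoxy]acetic acid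
Conditions: CF3CO2H, CH2Cl2, rt
Reagents that add atoms: none
Why: Acidolysis of the tert-butyl ester with loss of isobutene leaves the methyl benzoate and the aryl ethers intact.

Step 3
Reactants: 4 2-[2,6-dimethoxy-4-(methoxycarbonyl)phenoxy]acetic acid; 5 (R)-4-benzyl-1,3-oxazolidin-2-one
Product: 7 methyl 4-{2-[(4R)-4-benzyl-2-oxo-1,3-oxazolidin-3-yl]-2-oxoethoxy}-3,5-dimethoxybenzoate, via mixed pivalic anhydride 6 (not isolated)
Conditions: t-BuCOCl, Et3N, THF, −20 °C; then LiCl, 5, rt
Reagents that add atoms: none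
Why: N-acylation of the oxazolidinone through a mixed pivalic anhydride, in which the LiCl/Et3N-activated oxazolidinone attacks the unhindered aryloxyacetyl carbonyl and not the pivaloyl carbonyl.

Step 4
Reactants: 7 methyl 4-{2-[(4R)-4-benzyl-2-oxo-1,3-oxazolidin-3-yl]-2-oxoethoxy}-3,5-dimethoxybenzoate; 8 4-(benzyloxy)benzaldehyde
Product: 10 methyl 4-{[(1S,2S)-3-[(4R)-4-benzyl-2-oxo-1,3-oxazolidin-3-yl]-1-[4-(benzyloxy)phenyl]-1-hydroxy-3-oxopropan-2-yl]oxy}-3,5-dimethoxybenzoate, via trimethylsilyl ether 9 (not isolated)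
Conditions: MgCl2 (0.2 equiv), Et3N, Me3SiCl, EtOAc, 23 °C; then 1 M HCl, THF, 0 °C
Reagents that add atoms: none
Why: MgCl2-catalysed direct anti-aldol reaction of an N-acyloxazolidinone with an aromatic aldehyde, in which the magnesium-chelated Z-enolate should react through a closed boat transition state on the face opposite the benzyl group, so that the (4R)-auxiliary sets C8'' as S and C7'' as S in the anti (erythro) relationship, with silylation of the aldolate providing turnover.

Step 5
Reactants: 10 methyl 4-{[(1S,2S)-3-[(4R)-4-benzyl-2-oxo-1,3-oxazolidin-3-yl]-1-[4-(benzyloxy)phenyl]-1-hydroxy-3-oxopropan-2-yl]oxy}-3,5-dimethoxybenzoate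
Product: 11 methyl 4-{[(1S,2R)-1-[4-(benzyloxy)phenyl]-1,3-dihydroxypropan-2-yl]oxy}-3,5-dimethoxybenzoate
Conditions: NaBH4, THF–H2O, 0 °C → rt
Reagents that add atoms: none
Why: Reductive cleavage of the N-acyloxazolidinone, in which borohydride attacks the exocyclic imide carbonyl and reduces the acyl group to the primary alcohol while the methyl benzoate is not reduced and both stereocentres are untouched.

Step 6
Reactants: 11 methyl 4-{[(1S,2R)-1-[4-(benzyloxy)phenyl]-1,3-dihydroxypropan-2-yl]oxy}-3,5-dimethoxybenzoate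
Product: 12 methyl 4-{[(4S,5R)-4-[4-(benzyloxy)phenyl]-2,2-dimethyl-1,3-dioxan-5-yl]oxy}-3,5-dimethoxybenzoate
Conditions: 2,2-dimethoxypropane, pyridinium p-toluenesulfonate, acetone, rt
Reagents that add atoms: 2,2-dimethoxypropane, COC(C)(C)OC
Why: Acid-catalysed transketalisation of the 1,3-diol gives the six-membered dioxane, the only cyclic acetal available, under acid mild enough not to ionise the electron-rich benzylic C–O bond, and the acetonide later shields the β-aryl ether from base-induced cleavage.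

Step 7
Reactants: 12 methyl 4-{[(4S,5R)-4-[4-(benzyloxy)phenyl]-2,2-dimethyl-1,3-dioxan-5-yl]oxy}-3,5-dimethoxybenzoate; 13 methyl acetate
Product: 14 methyl 3-ArB-3-oxopropanoate
Conditions: LiN(SiMe3)2 (4 equiv), 13 (4 equiv), THF, −78 °C; then 12, −78 → 0 °C; aq. NH4Cl
Reagents that add atoms: none
Why: Crossed Claisen condensation in which the excess lithium enolate of methyl acetate adds to the non-enolisable aryl ester and deprotonation of the β-keto ester product drives the reaction forward.

Step 8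
Reactants: 14 methyl 3-ArB-3-oxopropanoate
Product: 15 methyl (2E)-3-ArB-3-methoxyprop-2-enoate
Conditions: KN(SiMe3)2, THF–DMPU, −78 °C; then CF3SO3CH3, −78 → 0 °C
Reagents that add atoms: methyl trifluoromethanesulfonate, COS(=O)(=O)C(F)(F)F
Why: O-alkylation of a β-keto ester enolate, where a dissociated potassium enolate in a dipolar cosolvent and a hard methylating agent should favour oxygen over carbon, and the enol ether geometry is of no consequence because both isomers converge in step 10.

Step 9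
Reactants: 15 methyl (2E)-3-ArB-3-methoxyprop-2-enoate; 16 4-hydroxy-6-methyl-2H-pyran-2-one
Product: 17 4-hydroxy-6-[(3E)-4-ArB-4-methoxy-2-oxobut-3-en-1-yl]-2H-pyran-2-one
Conditions: 16 (3 equiv), LiN(i-Pr)2 (6 equiv), THF, −78 → 0 °C; then 15, 0 °C → rt; cold 0.5 M HCl to pH 4
Reagents that add atoms: none
Why: Claisen-type C-acylation of the dilithio dianion of the pyranone at its 6-methylene terminus by a methyl ester that has no acidic hydrogen, with 1,2-attack at the ester carbonyl favoured because the β-carbon is fully substituted, and with excess dianion supplied because the product is held as its enolate.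

Step 10
Reactants: 17 4-hydroxy-6-[(3E)-4-ArB-4-methoxy-2-oxobut-3-en-1-yl]-2H-pyran-2-one
Product: 20 2-ArB-5,7-dihydroxy-4H-chromen-4-one, via triketo ester 18 (not isolated), via trihydroxyphenyl enone 19 (not isolated)
Conditions: Mg(OCH3)2 (8 equiv), CH3OH, reflux; then cold 1 M HCl to pH 4
Reagents that add atoms: none
Why: Proposed new method: methoxide delivered from magnesium should open the lactone of 17 at the pyranone C2 carbonyl to the magnesium-chelated 3,5,7-trioxo ester 18, whose carbanion at chain C6 (the future C4a) attacks the ester carbon (the future C8a) in a Claisen condensation, after which the cyclohexanetrione enolises to the 2,4,6-trihydroxyphenyl ketone 19 and an ortho phenoxide adds to the methoxy-bearing enone carbon and expels methoxide to form O1–C2. The closest known reaction type is the Mg(OCH3)2-mediated Claisen cyclisation of 3,5,7-triketo esters, also when released from 4-hydroxy-6-(2-oxoalkyl)-2-pyranones, to acylphloroglucinols, joined here to the familiar addition–elimination closure of 2-hydroxyaryl β-alkoxy enones to chromones. Ring A closes 6-exo-trig onto the ester carbonyl and ring C closes 6-endo-trig at the enone β-carbon followed by loss of methanol. No stereocentre is formed, and the two dioxane stereocentres carry no acidic hydrogen and lie far from every reacting centre. The step needs Claisen closure to beat aldol closure onto the C7 carbonyl of the chain (which would give a resorcylate) and carbon-Michael closure onto the enol ether carbon; the substrate secures this by making the terminal carbonyl a vinylogous ester, a poor aldol acceptor with no enolisable position beyond it, while magnesium chelation of the 3,5-dicarbonyl unit holds the C6 carbanion against the ester. Oxygen closure of the chain to a 4-pyranone would be reversible in methoxide and should drain back towards the aromatic product.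

Step 11
Reactants: 20 2-ArB-5,7-dihydroxy-4H-chromen-4-one
Product: 21 2-(4-{[(1S,2R)-1-[4-(benzyloxy)phenyl]-1,3-dihydroxypropan-2-yl]oxy}-3,5-dimethoxyphenyl)-5,7-dihydroxy-4H-chromen-4-one
Conditions: AcOH–H2O–THF (4:1:1), 40 °C
Reagents that add atoms: none
Why: Acid-catalysed acetal hydrolysis, in which the ketal carbon is protonated and cleaved far more readily than the benzylic C7''–O bond is ionised, so the diol should be released without epimerisation.

Step 12
Reactants: 21 2-(4-{[(1S,2R)-1-[4-(benzyloxy)phenyl]-1,3-dihydroxypropan-2-yl]oxy}-3,5-dimethoxyphenyl)-5,7-dihydroxy-4H-chromen-4-one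
Product: 22 2-(4-{[(1S,2R)-1,3-dihydroxy-1-(4-hydroxyphenyl)propan-2-yl]oxy}-3,5-dimethoxyphenyl)-5,7-dihydroxy-4H-chromen-4-one
Conditions: H2 (1 atm), 10% Pd/C, THF–CH3OH, rt
Reagents that add atoms: none
Why: Catalytic hydrogenolysis of the aryl benzyl ether, which is cleaved much faster than the secondary benzylic C7''–OH bond is broken or the chromone double bond is reduced, so stopping after uptake for one ether should deliver the target with both stereocentres intact.

**Compound list**

1 | methyl syringate (methyl 4-hydroxy-3,5-dimethoxybenzoate) | COC(=O)c1cc(OC)c(O)c(OC)c1 | starting material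
2 | tert-butyl bromoacetate | CC(C)(C)OC(=O)CBr | starting material
3 | tert-butyl 2-[2,6-dimethoxy-4-(methoxycarbonyl)phenoxy]acetate | COC(=O)c1cc(OC)c(OCC(=O)OC(C)(C)C)c(OC)c1 | intermediate
4 | 2-[2,6-dimethoxy-4-(methoxycarbonyl)phenoxy]acetic acid | COC(=O)c1cc(OC)c(OCC(=O)O)c(OC)c1 | intermediate
5 | (R)-4-benzyl-1,3-oxazolidin-2-one | O=C1N[C@H](Cc2ccccc2)CO1 | starting material
6 | 2-[2,6-dimethoxy-4-(methoxycarbonyl)phenoxy]acetic pivalic anhydride | COC(=O)c1cc(OC)c(OCC(=O)OC(=O)C(C)(C)C)c(OC)c1 | intermediate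
7 | methyl 4-{2-[(4R)-4-benzyl-2-oxo-1,3-oxazolidin-3-yl]-2-oxoethoxy}-3,5-dimethoxybenzoate | COC(=O)c1cc(OC)c(OCC(=O)N2[C@H](Cc3ccccc3)COC2=O)c(OC)c1 | intermediate
8 | 4-(benzyloxy)benzaldehyde | O=Cc1ccc(OCc2ccccc2)cc1 | starting material
9 | trimethylsilyl ether of aldol adduct 10 | COC(=O)c1cc(OC)c(O[C@H](C(=O)N2[C@H](Cc3ccccc3)COC2=O)[C@@H](O[Si](C)(C)C)c2ccc(OCc3ccccc3)cc2)c(OC)c1 | intermediate
10 | methyl 4-{[(1S,2S)-3-[(4R)-4-benzyl-2-oxo-1,3-oxazolidin-3-yl]-1-[4-(benzyloxy)phenyl]-1-hydroxy-3-oxopropan-2-yl]oxy}-3,5-dimethoxybenzoate | COC(=O)c1cc(OC)c(O[C@H](C(=O)N2[C@H](Cc3ccccc3)COC2=O)[C@@H](O)c2ccc(OCc3ccccc3)cc2)c(OC)c1 | intermediate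
11 | methyl 4-{[(1S,2R)-1-[4-(benzyloxy)phenyl]-1,3-dihydroxypropan-2-yl]oxy}-3,5-dimethoxybenzoate | COC(=O)c1cc(OC)c(O[C@H](CO)[C@@H](O)c2ccc(OCc3ccccc3)cc2)c(OC)c1 | intermediate
12 | methyl 4-{[(4S,5R)-4-[4-(benzyloxy)phenyl]-2,2-dimethyl-1,3-dioxan-5-yl]oxy}-3,5-dimethoxybenzoate | COC(=O)c1cc(OC)c(O[C@@H]2COC(C)(C)O[C@H]2c2ccc(OCc3ccccc3)cc2)c(OC)c1 | intermediate
13 | methyl acetate | CC(=O)OC | starting material
14 | methyl 3-ArB-3-oxopropanoate | COC(=O)CC(=O)c1cc(OC)c(O[C@@H]2COC(C)(C)O[C@H]2c2ccc(OCc3ccccc3)cc2)c(OC)c1 | intermediate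
15 | methyl (2E)-3-ArB-3-methoxyprop-2-enoate | COC(=O)/C=C(/OC)c1cc(OC)c(O[C@@H]2COC(C)(C)O[C@H]2c2ccc(OCc3ccccc3)cc2)c(OC)c1 | intermediate
16 | 4-hydroxy-6-methyl-2H-pyran-2-one | Cc1cc(O)cc(=O)o1 | starting material
17 | 4-hydroxy-6-[(3E)-4-ArB-4-methoxy-2-oxobut-3-en-1-yl]-2H-pyran-2-one | O=c1cc(O)cc(CC(=O)/C=C(/OC)c2cc(OC)c(O[C@@H]3COC(C)(C)O[C@H]3c3ccc(OCc4ccccc4)cc3)c(OC)c2)o1 | intermediate
18 | methyl (8E)-9-ArB-9-methoxy-3,5,7-trioxonon-8-enoate | COC(=O)CC(=O)CC(=O)CC(=O)/C=C(/OC)c1cc(OC)c(O[C@@H]2COC(C)(C)O[C@H]2c2ccc(OCc3ccccc3)cc2)c(OC)c1 | intermediate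
19 | (2E)-3-ArB-3-methoxy-1-(2,4,6-trihydroxyphenyl)prop-2-en-1-one | O=C(/C=C(/OC)c1cc(OC)c(O[C@@H]2COC(C)(C)O[C@H]2c2ccc(OCc3ccccc3)cc2)c(OC)c1)c1c(O)cc(O)cc1O | intermediate
20 | 2-ArB-5,7-dihydroxy-4H-chromen-4-one | COc1cc(-c2cc(=O)c3c(O)cc(O)cc3o2)cc(OC)c1O[C@@H]1COC(C)(C)O[C@H]1c1ccc(OCc2ccccc2)cc1 | intermediate
21 | 2-(4-{[(1S,2R)-1-[4-(benzyloxy)phenyl]-1,3-dihydroxypropan-2-yl]oxy}-3,5-dimethoxyphenyl)-5,7-dihydroxy-4H-chromen-4-one | COc1cc(-c2cc(=O)c3c(O)cc(O)cc3o2)cc(OC)c1O[C@H](CO)[C@@H](O)c1ccc(OCc2ccccc2)cc1 | intermediate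
22 | 2-(4-{[(1S,2R)-1,3-dihydroxy-1-(4-hydroxyphenyl)propan-2-yl]oxy}-3,5-dimethoxyphenyl)-5,7-dihydroxy-4H-chromen-4-one | COc1cc(-c2cc(=O)c3c(O)cc(O)cc3o2)cc(OC)c1O[C@H](CO)[C@@H](O)c1ccc(O)cc1 | target

**Step count and risks**

Total step count: 12. Longest linear sequence: 12 steps (from methyl syringate 1).

Steps most likely to fail:

1. Step 10 (proposed new method). The chain may close by aldol onto the vinylogous ester carbonyl or by carbon-Michael attack on the enol ether carbon instead of by Claisen condensation. The magnesium pyranone salt may also resist ring opening, or the enol ether may be lost before ring A is formed.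
   Fallback by the known diketone route, setting out from 12: saponification (LiOH, THF–CH3OH–H2O) would give 4-{[(4S,5R)-4-[4-(benzyloxy)phenyl]-2,2-dimethyl-1,3-dioxan-5-yl]oxy}-3,5-dimethoxybenzoic acid F1. 1,1'-Carbonyldiimidazole would convert it into the acyl imidazole ArB–CO–imidazol-1-yl F2. The lithium polyanion of 2',4',6'-trihydroxyacetophenone (LiN(SiMe3)2, THF, −78 °C → rt) would be C-acylated by F2 to the Baker–Venkataraman-type diketone 1-ArB-3-(2,4,6-trihydroxyphenyl)propane-1,3-dione F3. Cyclodehydration of F3 in warm aqueous AcOH would close ring C and is expected to remove the acetonide in the same operation, so the sequence comes back to the route at 21.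

2. Step 4. The polyoxygenated aryloxy group may sequester magnesium and stop turnover, or the closed boat pathway may not be followed, so that facial or syn/anti selectivity is eroded.
   Fallback setting out from 4: acylation of (S)-4-benzyl-1,3-oxazolidin-2-one through 6 would give methyl 4-{2-[(4S)-4-benzyl-2-oxo-1,3-oxazolidin-3-yl]-2-oxoethoxy}-3,5-dimethoxybenzoate F4. The boron-enolate syn-aldol (n-Bu2BOSO2CF3, i-Pr2NEt, CH2Cl2, −78 °C, then 8), whose facial sense is well established, would give the (1R,2S) syn adduct with the (4S)-auxiliary F5, carrying the correct C8'' and the wrong C7''. NaBH4 in THF–H2O would give the threo diol methyl 4-{[(1R,2R)-1-[4-(benzyloxy)phenyl]-1,3-dihydroxypropan-2-yl]oxy}-3,5-dimethoxybenzoate F6. DDQ would oxidise the benzylic hydroxyl selectively to the ketol methyl 4-{[(2R)-1-[4-(benzyloxy)phenyl]-3-hydroxy-1-oxopropan-2-yl]oxy}-3,5-dimethoxybenzoate F7. Reduction of F7 with NaBH4 at −20 °C (or Zn(BH4)2 under chelation control), which is normally erythro-selective for 2-(2,6-dimethoxyphenoxy)-3-hydroxy-1-arylpropan-1-ones, should then give 11, where the route is rejoined; any threo diol would be returned to the oxidation.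

3. Step 9. The vinylogous carbonate carbonyl may be too weak an electrophile, the dianion may attack the β-carbon and displace methoxide, or proton transfer may quench the dianion before acylation.
   Fallback setting out from 15, replacing the acylation by an aldehyde addition and oxidation: reduction with i-Bu2AlH (CH2Cl2, −78 °C, basic work-up) would give (2E)-3-ArB-3-methoxyprop-2-en-1-ol F8. MnO2 would oxidise it to (2E)-3-ArB-3-methoxyprop-2-enal F9. The dilithio dianion of 16 would add 1,2 to this aldehyde to give 4-hydroxy-6-[(3E)-4-ArB-2-hydroxy-4-methoxybut-3-en-1-yl]-2H-pyran-2-one F10 (both carbinol epimers), which must be kept under buffered conditions. Dess–Martin periodinane with NaHCO3 would then oxidise F10 to 17, where the route is rejoined.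

**Further compounds**

F1 | step 10 | 4-{[(4S,5R)-4-[4-(benzyloxy)phenyl]-2,2-dimethyl-1,3-dioxan-5-yl]oxy}-3,5-dimethoxybenzoic acid | OC(=O)c1cc(OC)c(O[C@@H]2COC(C)(C)O[C@H]2c2ccc(OCc3ccccc3)cc2)c(OC)c1
F2 | step 10 | ArB–CO–imidazol-1-yl (acyl imidazole of F1) | O=C(c1cc(OC)c(O[C@@H]2COC(C)(C)O[C@H]2c2ccc(OCc3ccccc3)cc2)c(OC)c1)n1ccnc1
F3 | step 10 | 1-ArB-3-(2,4,6-trihydroxyphenyl)propane-1,3-dione | O=C(CC(=O)c1cc(OC)c(O[C@@H]2COC(C)(C)O[C@H]2c2ccc(OCc3ccccc3)cc2)c(OC)c1)c1c(O)cc(O)cc1O
F4 | step 4 | methyl 4-{2-[(4S)-4-benzyl-2-oxo-1,3-oxazolidin-3-yl]-2-oxoethoxy}-3,5-dimethoxybenzoate | COC(=O)c1cc(OC)c(OCC(=O)N2[C@@H](Cc3ccccc3)COC2=O)c(OC)c1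
F5 | step 4 | methyl 4-{[(1R,2S)-3-[(4S)-4-benzyl-2-oxo-1,3-oxazolidin-3-yl]-1-[4-(benzyloxy)phenyl]-1-hydroxy-3-oxopropan-2-yl]oxy}-3,5-dimethoxybenzoate | COC(=O)c1cc(OC)c(O[C@H](C(=O)N2[C@@H](Cc3ccccc3)COC2=O)[C@H](O)c2ccc(OCc3ccccc3)cc2)c(OC)c1
F6 | step 4 | methyl 4-{[(1R,2R)-1-[4-(benzyloxy)phenyl]-1,3-dihydroxypropan-2-yl]oxy}-3,5-dimethoxybenzoate | COC(=O)c1cc(OC)c(O[C@H](CO)[C@H](O)c2ccc(OCc3ccccc3)cc2)c(OC)c1
F7 | step 4 | methyl 4-{[(2R)-1-[4-(benzyloxy)phenyl]-3-hydroxy-1-oxopropan-2-yl]oxy}-3,5-dimethoxybenzoate | COC(=O)c1cc(OC)c(O[C@H](CO)C(=O)c2ccc(OCc3ccccc3)cc2)c(OC)c1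
F8 | step 9 | (2E)-3-ArB-3-methoxyprop-2-en-1-ol | OC/C=C(/OC)c1cc(OC)c(O[C@@H]2COC(C)(C)O[C@H]2c2ccc(OCc3ccccc3)cc2)c(OC)c1
F9 | step 9 | (2E)-3-ArB-3-methoxyprop-2-enal | O=C/C=C(/OC)c1cc(OC)c(O[C@@H]2COC(C)(C)O[C@H]2c2ccc(OCc3ccccc3)cc2)c(OC)c1
F10 | step 9 | 4-hydroxy-6-[(3E)-4-ArB-2-hydroxy-4-methoxybut-3-en-1-yl]-2H-pyran-2-one (both carbinol epimers) | O=c1cc(O)cc(CC(O)/C=C(/OC)c2cc(OC)c(O[C@@H]3COC(C)(C)O[C@H]3c3ccc(OCc4ccccc4)cc3)c(OC)c2)o1
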